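Atoms carry the numbers of their order in the target SMILES. The route rests on opening the spiro hemiketal tetrahydropyran (O9, C3, C5, C6, C7, C8) at C7–C8 and O9–C3, which leaves formaldehyde and a 1-silyloxydiene, C3(OSi)=C5–C6=C7, exocyclic on the one-carbon bridge C7 of the tetracyclic azabicyclo[4.3.1]decene dienoate. One oxa-Diels–Alder step should then form both ring bonds, the quaternary spiro centre C7 and the masked hemiketal C3. The precursor is built with defined geometry, (Z)-enol ether and side chain syn to C10, so that only oxygen and the C10–H unit lie inside the cisoid diene. The core comes from cycloheptane-1,3-dione by Michael, double Mannich, Nazarov and aldol ring closures.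

Key step: step 13

Assumption: the hemiketal carbon C3 can equilibrate by ring–chain tautomerism, and the epimer drawn for the target is taken to be its resting form. Racemates 6–10 are written without stereodescriptors, because the bridge fixes the relative configuration of C10 and C22.

Step 1
Reactants: 1 cycloheptane-1,3-dione; 2 methyl acrylate
Product: 3 methyl 3-(2,7-dioxocycloheptyl)propanoate
Conditions: Et3N (20 mol%), MeCN, 50 °C
Reagents that add atoms: none
Why: Michael addition of the acidic C–H between the two carbonyl groups (future C22) to the acrylate, with one equivalent of acceptor to limit double addition.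

Step 2
Reactants: 3 methyl 3-(2,7-dioxocycloheptyl)propanoate; 4 methylamine; 5 formaldehyde (as paraformaldehyde, 2 equiv)
Product: 6 methyl 3-(8-methyl-2,10-dioxo-8-azabicyclo[4.3.1]decan-1-yl)propanoate (racemate)
Conditions: MeNH2 (33% in EtOH), (CH2O)n, AcOH, EtOH, 70 °C
Reagents that add atoms: none
Why: Double Mannich annulation, in which C22 is aminomethylated first and the derived N-methyliminium ion closes onto the α′-methylene C10; the bridge can only form cis, so C22 and C10 should arise in the required relative configuration.

Step 3
Reactants: 6 racemic bicyclic amino dione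
Product: 7 methyl 3-[8-methyl-10-oxo-2-(trifluoromethylsulfonyloxy)-8-azabicyclo[4.3.1]dec-2-en-1-yl]propanoate (racemate; C13=C14 enol triflate)
Conditions: KHMDS, THF, −78 °C; PhNTf2, −78 → 0 °C
Reagents that add atoms: N-phenylbis(trifluoromethanesulfonimide), O=S(=O)(N(c1ccccc1)S(=O)(=O)C(F)(F)F)C(F)(F)F
Why: Enol triflate formation, regiospecific because the bridge ketone C7 lies between a quaternary carbon and a bridgehead, so only C13 of the C14 ketone can be enolised.

Step 4
Reactants: 7 racemic vinyl triflate
Product: 8 methyl 3-(2-acryloyl-8-methyl-10-oxo-8-azabicyclo[4.3.1]dec-2-en-1-yl)propanoate (racemate; divinyl ketone with C15 as carbonyl carbon)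
Conditions: CO (1 atm), Bu3SnCH=CH2, Pd(PPh3)4 (5 mol%), LiCl, THF, 55 °C
Reagents that add atoms: carbon monoxide, [C-]#[O+]; tributyl(vinyl)stannane, C=C[Sn](CCCC)(CCCC)CCCC
Why: Carbonylative Stille coupling, in which oxidative addition of the vinyl triflate, CO insertion and vinyl transfer from tin should give the cross-conjugated dienone.

Step 5
Reactants: 8 racemic divinyl ketone
Product: 9 racemic tricyclic enone keto ester (ring A closed as a cyclopentenone with C15=O and C13=C14; bridge ketone C7 and propanoate chain on C22 unchanged)
Conditions: MeSO3H, CH2Cl2, 0 °C → rt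
Reagents that add atoms: none
Why: Nazarov cyclisation, a conrotatory 4π-electrocyclisation of the protonated dienone forming C13–C28, followed by loss of the C13 proton to the more substituted ring-fusion enone; the protonated amine cannot add to the vinyl ketone.

Step 6
Reactants: 9 racemic tricyclic enone keto ester
Product: 10 racemic tetracyclic keto dienoate (C7 ketone; C13=C14–C15=C16–CO2Me)
Conditions: NaOMe (0.5 equiv), MeOH, 65 °C
Reagents that add atoms: none
Why: Intramolecular aldol condensation, in which the ester enolate carbon C16 adds to the C15 ketone in a five-membered closure and E1cB dehydration gives the fully conjugated dienoate, the thermodynamic sink of the reversible enolisations.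

Step 7
Reactants: 10 racemic tetracyclic keto dienoate
Product: 11 tetracyclic keto dienoate, single enantiomer with the C10 and C22 configuration of the target
Conditions: preparative chiral SFC, amylose tris(3,5-dimethylphenylcarbamate) phase, CO2/MeOH, 0.1% Et2NH
Reagents that add atoms: none
Why: Resolution by chromatography on a chiral stationary phase; C22 is quaternary and C10 a bridgehead, so the enantiomer is configurationally stable, and its absolute configuration would be assigned by anomalous-dispersion X-ray analysis of a crystalline salt.

Step 8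
Reactants: 12 ethyl vinyl ketone
Product: 13 2-(2-bromoethyl)-2-ethyl-1,3-dioxolane
Conditions: HBr (g), HOCH2CH2OH, CH2Cl2, 0 °C → rt
Reagents that add atoms: hydrogen bromide, Br; ethylene glycol, OCCO
Why: Conjugate addition of HBr to the enone with ketalisation in the same flask, a standard hydrobromination–ketalisation of alkyl vinyl ketones.

Step 9
Reactants: 13 2-(2-bromoethyl)-2-ethyl-1,3-dioxolane; 11 enantiopure tetracyclic keto dienoate
Product: 16 tertiary carbinol carrying OH and the 2-(2-ethyl-1,3-dioxolan-2-yl)ethyl chain on C7 (carbinol configuration not assigned), via Grignard reagent 14 (not isolated), via organocerium reagent 15 (not isolated)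
Conditions: Mg, THF, 30 °C; CeCl3, THF, −78 °C; 11, −78 → 0 °C
Reagents that add atoms: none
Why: 1,2-Addition of an organocerium reagent, which is weakly basic and strongly nucleophilic, so it should add to the hindered, non-enolisable bridge ketone and spare the tetrasubstituted dienoate; the new carbinol centre is removed in step 10.

Step 10
Reactants: 16 tertiary carbinol
Product: 17 exocyclic alkene ketal (C6=C7, side chain syn to C10)
Conditions: Burgess reagent, toluene, 70 °C
Reagents that add atoms: none
Why: Burgess dehydration by syn-elimination of the sulfamate; C22 is quaternary and C10 a bridgehead, so only C6 offers a hydrogen and the exocyclic alkene must form, with the chain expected on the side of the smaller bridgehead C10.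

Step 11
Reactants: 17 exocyclic alkene ketal
Product: 18 β,γ-unsaturated ethyl ketone (C7=C6–C5H2–C3(=O)–Et)
Conditions: 1 M HCl, THF, rt
Reagents that add atoms: water, O
Why: Acid-catalysed ketal hydrolysis; dilute acid at room temperature should not move the trisubstituted alkene into conjugation.

Step 12
Reactants: 18 β,γ-unsaturated ethyl ketone
Product: 19 tetracyclic dienoate carrying the exocyclic silyl dienol ether C3(OTBS)=C5–C6=C7 (C3=C5 Z with oxygen cis to C6; C6=C7 with C5 cis to C10)
Conditions: TBSOTf, Et3N, CH2Cl2, −20 → 0 °C
Reagents that add atoms: tert-butyldimethylsilyl trifluoromethanesulfonate, CC(C)(C)[Si](C)(C)OS(=O)(=O)C(F)(F)F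
Why: Soft enolisation and O-silylation (silyl enol ether formation); the C5 protons are both allylic and α to the ketone, so the conjugated dienol ether should form in preference to the C2 enol ether, and as the (Z)-isomer that minimises allylic strain.

Step 13
Reactants: 19 silyl dienol ether; 5 formaldehyde (from paraformaldehyde)
Product: 20 spiro-dihydropyran tert-butyldimethylsilyl ketal (C7–C8 and O9–C3 formed; C5=C6 in the ring)
Conditions: (CH2O)n, Me2AlCl (3 equiv), CH2Cl2, 0 °C; then 19, −78 → −30 °C; Et3N, aq. NaHCO3
Reagents that add atoms: none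
Why: Aluminium-bound formaldehyde is attacked by C7, the γ-terminus of the cisoid silyl dienol ether, and the aluminium alkoxide O9 then closes onto the silyloxocarbenium carbon C3, the Lewis acid-promoted oxa-Diels–Alder reaction (vinylogous Mukaiyama aldol, then ketalisation) of a 1-silyloxydiene with an aldehyde. The dihydropyran closes in the [4+2] sense, C7–C8 first and O9–C3 second, as a six-membered addition of oxygen to the oxocarbenium ion on the same face of the diene. C7 is controlled by the bicyclic core, because formaldehyde should enter on the π-face over the cycloheptene, which is flanked by trigonal C14, while the axial hydrogens on C23 and C26 and the aluminium-loaded nitrogen screen the aza-bridge face. C3 follows from suprafacial addition to the diene geometry set in steps 10 and 12 (OTBS and C10 both inside, hence cis) and can still equilibrate at the hemiketal stage. The step needs γ- over α-attack and a cisoid closure: formaldehyde is the smallest electrophile for a fully substituted terminus, only oxygen and the C10–H unit lie inside the s-cis diene, and one of the three equivalents of Lewis acid is held by N24.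

Step 14
Reactants: 20 spiro-dihydropyran silyl ketal
Product: 21 spiro-tetrahydropyran tert-butyldimethylsilyl ketal (C5–C6 saturated)
Conditions: 2-O2NC6H4SO2NHNH2, Et3N, CH2Cl2/i-PrOH, rt
Reagents that add atoms: none
Why: Diimide reduction by concerted syn transfer of H2, which should touch only the cis-disubstituted C5=C6 bond and leave the tetrasubstituted, ester-conjugated diene; no metal is present to hydrogenolyse the allylic ketal C–O bond.

Step 15
Reactants: 21 spiro-tetrahydropyran silyl ketal
Product: 22 CNP0192143.1 (target hemiketal)
Conditions: HF·pyridine, pyridine, THF, 0 °C → rt; aq. NaHCO3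
Reagents that add atoms: none
Why: Fluoride-mediated desilylation cleaves only the Si–O bond, so C3 keeps the configuration set in step 13; ring–chain tautomerism of the free hemiketal allows equilibration at C3, the drawn epimer being taken as the resting form.

Compound list
1 | cycloheptane-1,3-dione | O=C1CCCCC(=O)C1 | starting material
2 | methyl acrylate | C=CC(=O)OC | starting material
3 | methyl 3-(2,7-dioxocycloheptyl)propanoate | COC(=O)CCC1C(=O)CCCCC1=O | intermediate
4 | methylamine | CN | starting material
5 | formaldehyde (as paraformaldehyde) | C=O | starting material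
6 | methyl 3-(8-methyl-2,10-dioxo-8-azabicyclo[4.3.1]decan-1-yl)propanoate, racemate | O=C1C2CCCC(=O)C1(CCC(=O)OC)CN(C)C2 | intermediate
7 | methyl 3-[8-methyl-10-oxo-2-(trifluoromethylsulfonyloxy)-8-azabicyclo[4.3.1]dec-2-en-1-yl]propanoate, racemate | O=C1C2CCC=C(OS(=O)(=O)C(F)(F)F)C1(CCC(=O)OC)CN(C)C2 | intermediate
8 | methyl 3-(2-acryloyl-8-methyl-10-oxo-8-azabicyclo[4.3.1]dec-2-en-1-yl)propanoate, racemate | O=C1C2CCC=C(C(=O)C=C)C1(CCC(=O)OC)CN(C)C2 | intermediate
9 | tricyclic enone keto ester (cyclopentenone ring A fused at C13=C14), racemate | O=C1C2CCC3=C(C(=O)CC3)C1(CCC(=O)OC)CN(C)C2 | intermediate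
10 | tetracyclic keto dienoate (C7 ketone), racemate | O=C2C1CCC3=C4C(=C(C(=O)OC)CC42CN(C)C1)CC3 | intermediate
11 | tetracyclic keto dienoate, single enantiomer | O=C2[C@@H]1CCC3=C4C(=C(C(=O)OC)C[C@@]42CN(C)C1)CC3 | intermediate
12 | ethyl vinyl ketone | CCC(=O)C=C | starting material
13 | 2-(2-bromoethyl)-2-ethyl-1,3-dioxolane | CCC1(CCBr)OCCO1 | intermediate
14 | [2-(2-ethyl-1,3-dioxolan-2-yl)ethyl]magnesium bromide | CCC1(CC[Mg]Br)OCCO1 | intermediate (not isolated)
15 | [2-(2-ethyl-1,3-dioxolan-2-yl)ethyl]cerium dichloride | CCC1(CC[Ce](Cl)Cl)OCCO1 | intermediate (not isolated)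
16 | C7 tertiary carbinol with ketal side chain (C7 configuration not assigned) | CCC1(OCCO1)CCC2(O)[C@@H]1CCC3=C4C(=C(C(=O)OC)C[C@@]42CN(C)C1)CC3 | intermediate
17 | exocyclic C6=C7 alkene ketal, chain syn to C10 | CCC1(OCCO1)C/C=C2\[C@@H]1CCC3=C4C(=C(C(=O)OC)C[C@@]42CN(C)C1)CC3 | intermediate
18 | β,γ-unsaturated ethyl ketone | CCC(=O)C/C=C2\[C@@H]1CCC3=C4C(=C(C(=O)OC)C[C@@]42CN(C)C1)CC3 | intermediate
19 | tetracyclic dienoate with exocyclic (Z)-silyl dienol ether (key-step precursor) | CC/C(O[Si](C)(C)C(C)(C)C)=C/C=C2\[C@@H]1CCC3=C4C(=C(C(=O)OC)C[C@@]42CN(C)C1)CC3 | intermediate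
20 | spiro-dihydropyran TBS ketal (key-step product) | CC[C@@]1(O[Si](C)(C)C(C)(C)C)C=C[C@@]2(CO1)[C@@H]1CCC3=C4C(=C(C(=O)OC)C[C@@]42CN(C)C1)CC3 | intermediate
21 | spiro-tetrahydropyran TBS ketal | CC[C@@]1(O[Si](C)(C)C(C)(C)C)CC[C@@]2(CO1)[C@@H]1CCC3=C4C(=C(C(=O)OC)C[C@@]42CN(C)C1)CC3 | intermediate
22 | CNP0192143.1 | CC[C@@]1(O)CC[C@@]2(CO1)[C@@H]1CCC3=C4C(=C(C(=O)OC)C[C@@]42CN(C)C1)CC3 | target

Total step count: 15. Longest linear sequence: 14 steps (steps 1–7 and 9–15; step 8 is the side branch).

Steps most likely to fail

Step 13. Formaldehyde may bond through C5 instead of C7, the cisoid geometry may be lost before O9 closes onto C3 (open-chain aldol product), or bonding may occur on the aza-bridge face. The fallback sets out from 11 and returns at 22, building C7 from an aldehyde enolate instead of a dienol ether. A Wittig reaction with methoxymethylenetriphenylphosphorane should give the enol ether F1, and aqueous acid the C7 carbaldehyde F2. A base-mediated aldol reaction with formaldehyde 5 (K2CO3, MeOH) then makes C7 quaternary, the hydroxymethyl group (C8–O9) entering on the more open face, to give the hydroxy aldehyde F3. Horner–Wadsworth–Emmons olefination with dimethyl (2-oxobutyl)phosphonate should give the E-enone F4, and conjugate reduction with Stryker's reagent the hydroxy ketone F5, which closes on its own to 22. Should the more open face prove to be the aza-bridge face, F2 is instead added to ethyl vinyl ketone 12 (Michael addition) to give the keto aldehyde F6, whose aldehyde is reduced with NaBH(OAc)3 to reach F5 and 22 with the two C7 substituents exchanged.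

Step 5. Polymerisation of the vinyl ketone or cationic skeletal migration next to the quaternary C22 may outrun the electrocyclisation. The fallback sets out from 6 and returns at 9 without a cationic step. The C14 ketone is converted into its trimethylsilyl enol ether F7 (TMSOTf, Et3N), and Mukaiyama–Michael addition to acrolein (BF3·OEt2) should give the keto aldehyde F8. A triazolium-carbene catalysed intramolecular crossed benzoin reaction then closes ring A as the α-ketol F9, and dehydration (SOCl2, pyridine) should give 9.

Step 6. Enolisation of the enone at C27 or C12 and retro-aldol cleavage may outrun the ester aldol and its dehydration. The fallback sets out from 7 and returns at 10, replacing the aldol by an olefination. The ester enolate of 7 (LDA, −78 °C) is C-phosphorylated with diethyl chlorophosphite and oxidised in air to the phosphonate F10. Carbonylative Stille coupling then gives the dienone F11 and Nazarov cyclisation the enone F12, as in steps 4 and 5. An intramolecular Horner–Wadsworth–Emmons reaction (K2CO3, 18-crown-6, toluene) should close ring B and give 10.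

Further compounds
F1 | step 13 | C7 methoxymethylene enol ether (E/Z mixture) | COC=C2[C@@H]1CCC3=C4C(=C(C(=O)OC)C[C@@]42CN(C)C1)CC3
F2 | step 13 | C7 carbaldehyde (C7 epimers) | O=CC2[C@@H]1CCC3=C4C(=C(C(=O)OC)C[C@@]42CN(C)C1)CC3
F3 | step 13 | C7 quaternary hydroxymethyl aldehyde | O=C[C@@]2(CO)[C@@H]1CCC3=C4C(=C(C(=O)OC)C[C@@]42CN(C)C1)CC3
F4 | step 13 | (E)-enone with free C8 hydroxyl | CCC(=O)/C=C/[C@@]2(CO)[C@@H]1CCC3=C4C(=C(C(=O)OC)C[C@@]42CN(C)C1)CC3
F5 | step 13 | open-chain hydroxy ketone tautomer of 22 | CCC(=O)CC[C@@]2(CO)[C@@H]1CCC3=C4C(=C(C(=O)OC)C[C@@]42CN(C)C1)CC3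
F6 | step 13 | C7 quaternary keto aldehyde from Michael addition | CCC(=O)CC[C@@]2(C=O)[C@@H]1CCC3=C4C(=C(C(=O)OC)C[C@@]42CN(C)C1)CC3
F7 | step 5 | trimethylsilyl enol ether of 6 (racemate) | O=C1C2CCC=C(O[Si](C)(C)C)C1(CCC(=O)OC)CN(C)C2
F8 | step 5 | C13 3-oxopropyl keto aldehyde (racemate, C13 epimers) | O=C1C2CCC(CCC=O)C(=O)C1(CCC(=O)OC)CN(C)C2
F9 | step 5 | ring A α-ketol (racemate) | O=C1C2CCC3CCC(=O)C3(O)C1(CCC(=O)OC)CN(C)C2
F10 | step 6 | α-(diethoxyphosphoryl) ester vinyl triflate (racemate) | O=C1C2CCC=C(OS(=O)(=O)C(F)(F)F)C1(CC(C(=O)OC)P(=O)(OCC)OCC)CN(C)C2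
F11 | step 6 | α-(diethoxyphosphoryl) ester divinyl ketone (racemate) | O=C1C2CCC=C(C(=O)C=C)C1(CC(C(=O)OC)P(=O)(OCC)OCC)CN(C)C2
F12 | step 6 | α-(diethoxyphosphoryl) ester tricyclic enone (racemate) | O=C1C2CCC3=C(C(=O)CC3)C1(CC(C(=O)OC)P(=O)(OCC)OCC)CN(C)C2
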